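## Structural features

Atoms are numbered as in a bisabolane. The ring is C1–C6, with C1 the carbinol carbon, C3 the CHCl carbon and C4 the carbon bearing Br and the methyl group C15. The side chain is C7(=C14H2)–C8H2–C9H2–C10H(OH)–C11(=C12H2)–C13H3, joined to the ring through C1–C7.

Three of the four stereocentres lie in the single cyclohexane ring: C3 and C4 are adjacent, and C1 stands 1,3 to C3 and 1,4 to C4. The fourth, C10 (R), is four bonds of flexible chain away from C1 and cannot be relayed from the ring.

The SMILES string reads as (1S,3S,4S). C1–OH, C3–Cl and C15 lie on one face, and C7 and Br on the other. Br and Cl are therefore trans, Cl is cis-1,3 to OH, and Br is cis-1,4 to C7.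

The fragile groups are:
- the tertiary bromide (E1, E2, and reductive loss together with the vicinal chloride under metals or soft nucleophiles);
- the tertiary allylic C1–OH (ionisation by acids);
- two 1,1-disubstituted alkenes that compete for any electrophile.

The real difficulty is the C3/C4 pair. Br sits on the tertiary carbon and Cl on the secondary one, the reverse of what Br+/Cl− addition to a C3=C4 alkene delivers. The pair must also be placed in one absolute sense relative to C1.

The key step exploits the cis-1,4 relation of C7 to the C4 heteroatom, together with the anti relation of C3–Cl. When C7 is a carboxyl carbon, a two-atom bridge C7(=O)–O can span the ring from C1 to C4 as a 2-oxabicyclo[2.2.2]octan-3-one. An anti addition of Cl+ and carboxylate O across C3=C4 then fixes C3 and C4 from C1, with chlorine as the electrophile. The bridge oxygen marks the site and the face for bromide.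

## Logic of the disconnections

**C7=C14 (16 ⇒ 15 ⇒ 14).** After the two silyl groups are added back (15), the C7=C14 double bond is cut to the C7 ketone of 14. While C7 is a carbonyl carbon, C1–O is not allylic and cannot ionise, and no alkene stands next to the ring. All cationic chemistry at C4 can then be done earlier. The gain is one carbon and the removal of the most acid-labile group from every earlier step. The demand is a methylenation that is neither basic nor reducing, because C4–Br is already in place.

**C7–C8 (14 ⇒ 9 + 12, through 13).** This cut separates the ring, with its three stereocentres, from the chain with C10. Each half has its own source of chirality and the plan becomes convergent. The demand is an acyl substitution that stops at the ketone and a carbanion mild enough for a tertiary bromide.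

**C10–O/C11=C12 (12 ⇒ 11 ⇒ 10).** The protected allylic alcohol is traced to the C10–C11 epoxide and then to a trisubstituted alkene. The gain is that C10 is set by catalysis on a five-carbon commercial bromide. The demand is an isomerisation that breaks only C11–O.

**Functional groups at C7 and C1–O (9 ⇒ 8 ⇒ 7).** No skeletal bond is cut. The amide and the silyl ether are traced to the free hydroxy acid, and both steps must use weak bases only.

**C4–Br (7 ⇒ 6).** The C4–Br bond is cut and C4–O is closed back onto the C7 carboxyl. The tertiary bromide then comes from alkyl–oxygen cleavage at the only carbon of 6 that can carry positive charge. The gain is that the labile halide is replaced by a robust bicyclic compound. The demand is substitution at C4 with retention.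

**C3–Cl and C4–O (6 ⇒ 5, key disconnection).** Both bonds and the bicyclic ring are removed at once, leaving one stereocentre (C1) and one alkene. In one sentence, the route is a transannular chlorolactonisation of 5. Reversing the roles of the halogens (Cl+ first, Br− later) makes the electronic preference of C3=C4 work for the plan at both stages. The demand is capture at C4 by the carboxylate from the C7 face, faster than every other fate of the chlorinated alkene.

**C1–O (5 ⇒ 4 ⇒ 3 ⇒ 2 ⇒ 1).** C7 is adjusted to the alcohol level, and C6–H is traded for a C1–C6 epoxide. That epoxide is cut from an achiral allylic alcohol, which is a dihydroarene. The gain is that C1 comes from a reagent-controlled epoxidation with a predictable sense, starting from an arene. The demand is chemoselectivity for the allylic alkene over C3=C4.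

## Other disconnections considered

Alternative 1: cut C1–C7, the first cut that comes to mind. The forward key step would add the alkenyllithium A2 to (3S,4S)-4-bromo-3-chloro-4-methylcyclohexan-1-one A1.
- A1 carries the whole halogen problem unsolved: tertiary Br and secondary Cl against the electronic bias, in one absolute sense, on an alkene with no directing group.
- In A1 the C3–Cl bond is β to the carbonyl group. A hard, basic carbanion should therefore provoke enolisation with loss of chloride, or halogen–metal exchange at C4 with loss of the vicinal chloride.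
- C1 would be set last, only by the axial/equatorial preference of a ring that can flip between diaxial and diequatorial dihalide chairs.
- The chosen plan sets C1 first by reagent control and lets it govern C3 and C4, at the same number of C–C bond formations.

Alternative 2: cut C3–Cl and C4–Br last. The forward key step would be a hydroxyl-directed bromochlorination of the complete triene diol A3, possibly through the bromo ether A4 formed when C1–OH captures the bromonium ion.
- In the half-chair with the side chain equatorial and OH axial, the pathway in which trans-diaxial opening and attack at the tertiary carbon coincide is a halonium ion on the OH face, opened at C4. That puts Br on C3 and Cl on C4, with the halogens exchanged.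
- The target needs the bromonium ion anti to OH, opened at secondary C3. The electronic bias opposes this, and only a weak conformational preference supports it.
- Reversible bromine transfer would drain the material into the matched pathway.
- Re-opening A4 with a chloride Lewis acid faces the same C3/C4 choice, and its C1–O bond is tertiary and allylic and should ionise first.
- C10–OH can also close onto C7=C14 in a 5-exo mode.

Alternative 3: the biomimetic cut of both C–O bonds. The forward key step would be a double Schenck ene reaction of singlet oxygen with the bromochloro-γ-bisabolene A5, followed by reduction.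
- The step count would be low, but the tetrasubstituted C1=C7 alkene offers three kinds of allylic hydrogen (C14, C8, ring C2/C6).
- The C10=C11 alkene gives secondary and tertiary hydroperoxides.
- Nothing controls C10, and C1 is controlled only by remote halogens.
- A5 still needs the same contra-electronic bromochloride, now in the presence of two more electron-rich alkenes.
- The chosen plan answers each of these selectivity questions with a tether or a reagent.

Key step: step 5

Assumption: compounds 1 and 10 and the D-fructose-derived ketone catalyst are taken as commercial, and atom numbers in the steps are those defined under "Structural features".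

## Steps

Step 1
Reactants: 1 4-methylbenzyl alcohol
Product: 2 (4-methylcyclohexa-1,4-dien-1-yl)methanol
Conditions: Li, NH3(l), THF, EtOH, −78 to −33 °C; then MeOH
Reagents that add atoms: none
Why: Birch reduction; CH2O− and CH3 both act as donor substituents, so the ring is protonated at unsubstituted positions and both substituents end on sp2 carbons of the 1,4-diene. The alcohol reacts as its lithium alkoxide, a poor leaving group, which should hold back benzylic C–O cleavage; no stereocentre is formed.

Step 2
Reactants: 2 (4-methylcyclohexa-1,4-dien-1-yl)methanol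
Product: 3 [(1S,6S)-4-methyl-7-oxabicyclo[4.1.0]hept-3-en-1-yl]methanol
Conditions: Ti(OiPr)4 (0.1 equiv), L-(+)-diisopropyl tartrate (0.12 equiv), t-BuOOH, 4 Å molecular sieves, CH2Cl2, −20 °C
Reagents that add atoms: tert-butyl hydroperoxide, CC(C)(C)OO
Why: Sharpless asymmetric epoxidation; only the alkene of the titanium-bound allylic alcohol (C1=C6) is oxidised, so C3=C4 is left alone. With the L-(+)-tartrate, oxygen enters in the sense that turns (E)-2-hexen-1-ol into its (2S,3S)-epoxide, which here makes C1 and C6 both S. This is the only ring stereocentre set by a reagent.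

Step 3
Reactants: 3 [(1S,6S)-4-methyl-7-oxabicyclo[4.1.0]hept-3-en-1-yl]methanol
Product: 4 (1S)-1-(hydroxymethyl)-4-methylcyclohex-3-en-1-ol
Conditions: LiAlH4, THF, 0 °C to rt; aqueous work-up
Reagents that add atoms: none
Why: Hydride opening of a 2,3-epoxy alcohol; SN2 attack is possible only at secondary C6, because C1 is fully substituted. The C1–O bond is not touched, so C1 stays S and C6 becomes CH2.

Step 4
Reactants: 4 (1S)-1-(hydroxymethyl)-4-methylcyclohex-3-en-1-ol
Product: 5 (1S)-1-hydroxy-4-methylcyclohex-3-ene-1-carboxylic acid
Conditions: TEMPO (0.2 equiv), PhI(OAc)2 (2.2 equiv), MeCN–H2O, 0 °C to rt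
Reagents that add atoms: water, O
Why: Nitroxyl-catalysed oxidation of a primary alcohol through the aldehyde hydrate to the acid. The tertiary C1–OH cannot be oxidised and the oxoammonium salt does not add to a trisubstituted alkene, so C1 is unaffected.

Step 5
Reactants: 5 (1S)-1-hydroxy-4-methylcyclohex-3-ene-1-carboxylic acid
Product: 6 (1S,4S,6S)-6-chloro-4-hydroxy-1-methyl-2-oxabicyclo[2.2.2]octan-3-one
Conditions: 1,3-dichloro-5,5-dimethylhydantoin (0.55 equiv), quinuclidine (0.1 equiv), CHCl3, −40 to 0 °C, dark
Reagents that add atoms: 1,3-dichloro-5,5-dimethylhydantoin, CC1(C)N(Cl)C(=O)N(Cl)C1=O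
Why: The ammonium carboxylate of 5 folds C7 under the ring in a boat, Cl+ is passed to the opposite face of C3=C4, and the carboxylate oxygen attacks C4 in a near-concerted anti addition. The closest known reaction types are the halolactonisation of cyclohex-3-enecarboxylic acids and the haloetherification of α-terpineol to 2-halo-1,8-cineoles, which closes the same two-atom bridge onto the methyl-bearing alkene carbon. The δ-lactone ring is closed at C4 in a mode that is 6-exo when counted through C5–C6 and 6-endo when counted through C2–C3, and the two together give the 2-oxabicyclo[2.2.2]octan-3-one. C4 is controlled by the tether, since the oxygen can reach only the face of C4 that carries C7 at C1. C3 is controlled by the anti course of the addition, which puts Cl on the other face, cis to C1–OH. For regioselectivity, the chlorine-bridged ion of a trisubstituted alkene carries its charge on tertiary C4, so the electronic bias favours C4 over the γ-lactone mode at C3. For chemoselectivity, the ionised carboxylate must outrun the neutral, hindered C1–OH (which would have to build a more strained 7-oxabicyclo[2.2.1]heptane from the other face) and proton loss from C15, and the low temperature and non-polar solvent favour the pre-associated nucleophile.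

Step 6
Reactants: 6 (1S,4S,6S)-6-chloro-4-hydroxy-1-methyl-2-oxabicyclo[2.2.2]octan-3-one
Product: 7 (1S,3S,4S)-4-bromo-3-chloro-1-hydroxy-4-methylcyclohexane-1-carboxylic acid
Conditions: BBr3 (3 equiv), CH2Cl2, −78 to −30 °C; then ice-water
Reagents that add atoms: boron tribromide, BrB(Br)Br
Why: Lewis-acid alkyl–oxygen cleavage of a tertiary-alkyl lactone to a bromo acid, driven by B–O bond formation and by release of the boat strain. C3–Cl is antiperiplanar to the breaking C4–O bond, so chlorine should bridge its own face while the borate-bound carboxylate leaves. Bromide then enters tertiary C4 from the vacated face with overall retention, and C1–O is α to the carboxyl carbon and cannot ionise.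

Step 7
Reactants: 7 (1S,3S,4S)-4-bromo-3-chloro-1-hydroxy-4-methylcyclohexane-1-carboxylic acid
Product: 8 (1S,3S,4S)-4-bromo-3-chloro-1-hydroxy-N-methoxy-N,4-dimethylcyclohexane-1-carboxamide
Conditions: MeNH(OMe)·HCl, EDC·HCl, HOBt, N-methylmorpholine, CH2Cl2, 0 °C to rt
Reagents that add atoms: N,O-dimethylhydroxylamine hydrochloride, CNOC.Cl
Why: Carbodiimide amide coupling; the hindered tertiary OH does not compete with the amine. The weak base at or below room temperature should leave alone a tertiary bromide whose ionisation is slowed by the β-chlorine.

Step 8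
Reactants: 8 (1S,3S,4S)-4-bromo-3-chloro-1-hydroxy-N-methoxy-N,4-dimethylcyclohexane-1-carboxamide
Product: 9 (1S,3S,4S)-4-bromo-3-chloro-N-methoxy-N,4-dimethyl-1-(triethylsilyloxy)cyclohexane-1-carboxamide
Conditions: Et3SiOTf, 2,6-lutidine, CH2Cl2, −78 to 0 °C
Reagents that add atoms: triethylsilyl trifluoromethanesulfonate, CC[Si](CC)(CC)OS(=O)(=O)C(F)(F)F
Why: Silyl triflate silylation of a hindered tertiary alcohol with a non-nucleophilic base. It removes the acidic proton before the two organometallic steps and comes off together with the C10 silyl group at the end.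

Step 9
Reactants: 10 5-bromo-2-methylpent-2-ene
Product: 11 (3R)-3-(2-bromoethyl)-2,2-dimethyloxirane
Conditions: 1,2:4,5-di-O-isopropylidene-β-D-erythro-2,3-hexodiulo-2,6-pyranose (0.3 equiv), KHSO5, K2CO3, Bu4NHSO4, Na2B4O7 buffer, MeCN–CH2(OMe)2–H2O, 0 °C
Reagents that add atoms: potassium peroxymonosulfate, [K+].OOS(=O)(=O)[O-]
Why: Shi epoxidation; the dioxirane of the D-fructose-derived ketone attacks trisubstituted alkenes through the spiro transition state and gives the R configuration at the CH carbon, the future C10. The primary bromide is inert to the buffered oxidant.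

Step 10
Reactants: 11 (3R)-3-(2-bromoethyl)-2,2-dimethyloxirane
Product: 12 (3R)-5-bromo-3-(tert-butyldimethylsilyloxy)-2-methylpent-1-ene
Conditions: t-BuMe2SiOTf, DBU, toluene, −20 °C to rt
Reagents that add atoms: tert-butyldimethylsilyl trifluoromethanesulfonate, CC(C)(C)[Si](C)(C)OS(=O)(=O)C(F)(F)F
Why: Silyl triflate/amidine isomerisation of a trisubstituted epoxide to the allylic silyl ether, by O-silylation, heterolysis of the tertiary C11–O bond and loss of a methyl proton. The C10–O bond is never broken, so C10 stays R and the alcohol emerges already protected.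

Step 11
Reactants: 12 (3R)-5-bromo-3-(tert-butyldimethylsilyloxy)-2-methylpent-1-ene; 9 (1S,3S,4S)-4-bromo-3-chloro-N-methoxy-N,4-dimethyl-1-(triethylsilyloxy)cyclohexane-1-carboxamide
Product: 14 (4R)-1-[(1S,3S,4S)-4-bromo-3-chloro-4-methyl-1-(triethylsilyloxy)cyclohexyl]-4-(tert-butyldimethylsilyloxy)-5-methylhex-5-en-1-one, via alkylmagnesium bromide 13 (not isolated)
Conditions: 12, Mg, THF, rt, solution decanted from Mg; then 9, THF, −40 to 0 °C; aq NH4Cl
Reagents that add atoms: none
Why: Weinreb ketone synthesis; the chelated tetrahedral adduct holds until work-up, so addition stops at the ketone and forms C7–C8. A primary alkylmagnesium reagent at low temperature, free of metallic Mg, is the least basic and least reducing carbanion that still acylates, and no stereocentre is touched.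

Step 12
Reactants: 14 (4R)-1-[(1S,3S,4S)-4-bromo-3-chloro-4-methyl-1-(triethylsilyloxy)cyclohexyl]-4-(tert-butyldimethylsilyloxy)-5-methylhex-5-en-1-one
Product: 15 (1S,3S,4S)-4-bromo-3-chloro-4-methyl-1-[(5R)-5-(tert-butyldimethylsilyloxy)-6-methylhepta-1,6-dien-2-yl]-1-(triethylsilyloxy)cyclohexane
Conditions: Cp2Ti(μ-CH2)(μ-Cl)AlMe2, pyridine, toluene–THF, −40 °C to rt; Na2SO4·10H2O
Reagents that add atoms: Cp2Ti(μ-CH2)(μ-Cl)AlMe2 (written as Cp2Ti=CH2·ClAlMe2), C=[Ti](C1C=CC=C1)C1C=CC=C1.C[Al](C)Cl
Why: Tebbe methylenation; the small, non-basic titanium methylidene adds to hindered α-silyloxy ketones through an oxatitanacyclobutane, so E2 at C4 is not invited. Pyridine ties up Me2AlCl and keeps it from ionising C4–Br.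

Step 13
Reactants: 15 (1S,3S,4S)-4-bromo-3-chloro-4-methyl-1-[(5R)-5-(tert-butyldimethylsilyloxy)-6-methylhepta-1,6-dien-2-yl]-1-(triethylsilyloxy)cyclohexane
Product: 16 (1S,3S,4S)-4-bromo-3-chloro-1-[(5R)-5-hydroxy-6-methylhepta-1,6-dien-2-yl]-4-methylcyclohexan-1-ol
Conditions: HF·pyridine, pyridine, THF, 0 °C to rt
Reagents that add atoms: none
Why: Fluoride desilylation of both ethers in a buffered, weakly acidic medium. It avoids basic fluoride, which could eliminate HBr, and it is not acidic enough to ionise the tertiary allylic C1–OH.

## Compound list

1 | 4-methylbenzyl alcohol | Cc1ccc(CO)cc1 | starting material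
2 | (4-methylcyclohexa-1,4-dien-1-yl)methanol | OCC1=CCC(C)=CC1 | intermediate
3 | [(1S,6S)-4-methyl-7-oxabicyclo[4.1.0]hept-3-en-1-yl]methanol | OC[C@]12O[C@H]1CC(C)=CC2 | intermediate
4 | (1S)-1-(hydroxymethyl)-4-methylcyclohex-3-en-1-ol | OC[C@]1(O)CCC(C)=CC1 | intermediate
5 | (1S)-1-hydroxy-4-methylcyclohex-3-ene-1-carboxylic acid | OC(=O)[C@]1(O)CCC(C)=CC1 | intermediate
6 | (1S,4S,6S)-6-chloro-4-hydroxy-1-methyl-2-oxabicyclo[2.2.2]octan-3-one | O=C1[C@]2(O)CC[C@](C)(O1)[C@@H](Cl)C2 | intermediate
7 | (1S,3S,4S)-4-bromo-3-chloro-1-hydroxy-4-methylcyclohexane-1-carboxylic acid | OC(=O)[C@]1(O)CC[C@](C)(Br)[C@@H](Cl)C1 | intermediate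
8 | (1S,3S,4S)-4-bromo-3-chloro-1-hydroxy-N-methoxy-N,4-dimethylcyclohexane-1-carboxamide | CON(C)C(=O)[C@]1(O)CC[C@](C)(Br)[C@@H](Cl)C1 | intermediate
9 | (1S,3S,4S)-4-bromo-3-chloro-N-methoxy-N,4-dimethyl-1-(triethylsilyloxy)cyclohexane-1-carboxamide | CON(C)C(=O)[C@]1(O[Si](CC)(CC)CC)CC[C@](C)(Br)[C@@H](Cl)C1 | intermediate
10 | 5-bromo-2-methylpent-2-ene | CC(C)=CCCBr | starting material
11 | (3R)-3-(2-bromoethyl)-2,2-dimethyloxirane | CC1(C)O[C@@H]1CCBr | intermediate
12 | (3R)-5-bromo-3-(tert-butyldimethylsilyloxy)-2-methylpent-1-ene | C=C(C)[C@H](O[Si](C)(C)C(C)(C)C)CCBr | intermediate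
13 | [(3R)-3-(tert-butyldimethylsilyloxy)-4-methylpent-4-en-1-yl]magnesium bromide | C=C(C)[C@H](O[Si](C)(C)C(C)(C)C)CC[Mg]Br | intermediate
14 | (4R)-1-[(1S,3S,4S)-4-bromo-3-chloro-4-methyl-1-(triethylsilyloxy)cyclohexyl]-4-(tert-butyldimethylsilyloxy)-5-methylhex-5-en-1-one | C=C(C)[C@H](O[Si](C)(C)C(C)(C)C)CCC(=O)[C@]1(O[Si](CC)(CC)CC)CC[C@](C)(Br)[C@@H](Cl)C1 | intermediate
15 | (1S,3S,4S)-4-bromo-3-chloro-4-methyl-1-[(5R)-5-(tert-butyldimethylsilyloxy)-6-methylhepta-1,6-dien-2-yl]-1-(triethylsilyloxy)cyclohexane | C=C(C)[C@H](O[Si](C)(C)C(C)(C)C)CCC(=C)[C@]1(O[Si](CC)(CC)CC)CC[C@](C)(Br)[C@@H](Cl)C1 | intermediate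
16 | (1S,3S,4S)-4-bromo-3-chloro-1-[(5R)-5-hydroxy-6-methylhepta-1,6-dien-2-yl]-4-methylcyclohexan-1-ol | C=C(C)[C@H](O)CCC(=C)[C@]1(O)CC[C@](C)(Br)[C@@H](Cl)C1 | target

## Step count and least certain steps

Total step count: 13. The longest linear sequence is 11 steps (steps 1–8 and 11–13). The chain branch (steps 9 and 10) joins at step 11.

**Step 5 (key step).** Chlorine transfer is hardly reversible, so a wrong first event is not corrected. The likely failures are:
- loss of a C15 proton from the chlorine-bridged ion before the carboxylate arrives (ene-type allylic chlorination);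
- chlorine transfer to the C7 face followed by capture by C1–OH;
- O-chlorination of the α-hydroxy acid followed by decarboxylation.

The fallback brings chlorine in as the nucleophile. It sets out from 5.
- I2, KI and NaHCO3 should give (1S,4S,6S)-4-hydroxy-6-iodo-1-methyl-2-oxabicyclo[2.2.2]octan-3-one F1. Iodonium formation is reversible, and the γ-lactone mode would converge on the same next compound.
- NaOMe in MeOH should then give methyl (1R,3S,6S)-3-hydroxy-6-methyl-7-oxabicyclo[4.1.0]heptane-3-carboxylate F2, with the epoxide on the C7 face.
- Li2CuCl4 in THF should open it at the less hindered C3, in the trans-diaxial sense of the chair with the ester equatorial, to methyl (1S,3S,4S)-3-chloro-1,4-dihydroxy-4-methylcyclohexane-1-carboxylate F3.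
- F3 should close on warming with catalytic TsOH.

The fallback comes back to the route at 6.

**Step 6.** The C4 cation is destabilised by the β-chlorine and bridging by chlorine is weak. Three failures are likely: proton loss instead of bromide capture, partial capture from the chlorine face with erosion of configuration at C4, and re-closure of the bromo acid to the lactone during work-up.

The fallback makes the C4–Br bond by ionic hydrobromination. It sets out from 6. Acid-induced eliminative opening with CF3CO2H in CH2Cl2 should give (1S,5S)-5-chloro-1-hydroxy-4-methylcyclohex-3-ene-1-carboxylic acid F4. Dry HBr in CH2Cl2 at −78 °C should then add in the Markovnikov sense, with bromide entering anti to chlorine at high bromide concentration. Proton loss becomes harmless, since its outcome is simply re-protonated. The fallback comes back at 7.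

**Step 11.** The amide carbonyl is flanked by a fully substituted carbon, so addition may be slow. If so, the Grignard reagent may act as a base at C4–Br, reduce the vicinal dihalide by halogen–metal exchange, or cleave the N–O bond.

The fallback changes the electrophile and the oxidation level. It sets out from 9.
- iBu2AlH at −78 °C should give (1S,3S,4S)-4-bromo-3-chloro-4-methyl-1-(triethylsilyloxy)cyclohexane-1-carbaldehyde F5.
- F5 should accept 13 within minutes at −78 °C to give (4R)-1-[(1S,3S,4S)-4-bromo-3-chloro-4-methyl-1-(triethylsilyloxy)cyclohexyl]-4-(tert-butyldimethylsilyloxy)-5-methylhex-5-en-1-ol F6 as a mixture at C7.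
- Dess–Martin periodinane should erase the C7 centre.

The fallback comes back at 14.

**Step 12.** Methylenation may be slow at the hindered ketone. Prolonged contact with the aluminium by-product could then ionise the tertiary bromide.

The fallback is a Peterson olefination. It sets out from 14. Me3SiCH2MgCl with CeCl3 in THF at −78 °C should give (5R)-2-[(1S,3S,4S)-4-bromo-3-chloro-4-methyl-1-(triethylsilyloxy)cyclohexyl]-5-(tert-butyldimethylsilyloxy)-6-methyl-1-(trimethylsilyl)hept-6-en-2-ol F7. HF·pyridine should then bring about the acidic β-hydroxysilane elimination and both desilylations in one operation. The fallback comes back at 16.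

**Step 4.** The iodine reagent can bind the 1,2-diol as a cyclic ester. C1–C7 glycol cleavage may therefore compete with the nitroxyl cycle.

The fallback splits the oxidation at the aldehyde stage and uses oxidants that cannot form such an ester. It sets out from 4. Parikh–Doering oxidation (SO3·pyridine, DMSO, Et3N) should give (1S)-1-hydroxy-4-methylcyclohex-3-ene-1-carbaldehyde F8. Pinnick oxidation (NaClO2, NaH2PO4, large excess of 2-methylbut-2-ene) should complete the change. The fallback comes back at 5.

## Further compounds

F1 | step 5 | (1S,4S,6S)-4-hydroxy-6-iodo-1-methyl-2-oxabicyclo[2.2.2]octan-3-one | O=C1[C@]2(O)CC[C@](C)(O1)[C@@H](I)C2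
F2 | step 5 | methyl (1R,3S,6S)-3-hydroxy-6-methyl-7-oxabicyclo[4.1.0]heptane-3-carboxylate | COC(=O)[C@]1(O)CC[C@]2(C)O[C@@H]2C1
F3 | step 5 | methyl (1S,3S,4S)-3-chloro-1,4-dihydroxy-4-methylcyclohexane-1-carboxylate | COC(=O)[C@]1(O)CC[C@](C)(O)[C@@H](Cl)C1
F4 | step 6 | (1S,5S)-5-chloro-1-hydroxy-4-methylcyclohex-3-ene-1-carboxylic acid | OC(=O)[C@]1(O)CC=C(C)[C@@H](Cl)C1
F5 | step 11 | (1S,3S,4S)-4-bromo-3-chloro-4-methyl-1-(triethylsilyloxy)cyclohexane-1-carbaldehyde | O=C[C@]1(O[Si](CC)(CC)CC)CC[C@](C)(Br)[C@@H](Cl)C1
F6 | step 11 | (4R)-1-[(1S,3S,4S)-4-bromo-3-chloro-4-methyl-1-(triethylsilyloxy)cyclohexyl]-4-(tert-butyldimethylsilyloxy)-5-methylhex-5-en-1-ol | C=C(C)[C@H](O[Si](C)(C)C(C)(C)C)CCC(O)[C@]1(O[Si](CC)(CC)CC)CC[C@](C)(Br)[C@@H](Cl)C1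
F7 | step 12 | (5R)-2-[(1S,3S,4S)-4-bromo-3-chloro-4-methyl-1-(triethylsilyloxy)cyclohexyl]-5-(tert-butyldimethylsilyloxy)-6-methyl-1-(trimethylsilyl)hept-6-en-2-ol | C=C(C)[C@H](O[Si](C)(C)C(C)(C)C)CCC(O)(C[Si](C)(C)C)[C@]1(O[Si](CC)(CC)CC)CC[C@](C)(Br)[C@@H](Cl)C1
F8 | step 4 | (1S)-1-hydroxy-4-methylcyclohex-3-ene-1-carbaldehyde | O=C[C@]1(O)CCC(C)=CC1
A1 | alternative 1 | (3S,4S)-4-bromo-3-chloro-4-methylcyclohexan-1-one | O=C1CC[C@](C)(Br)[C@@H](Cl)C1
A2 | alternative 1 | [(5R)-5-(tert-butyldimethylsilyloxy)-6-methylhepta-1,6-dien-2-yl]lithium | C=C(C)[C@H](O[Si](C)(C)C(C)(C)C)CCC(=C)[Li]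
A3 | alternative 2 | (1S)-1-[(5R)-5-hydroxy-6-methylhepta-1,6-dien-2-yl]-4-methylcyclohex-3-en-1-ol | C=C(C)[C@H](O)CCC(=C)[C@]1(O)CCC(C)=CC1
A4 | alternative 2 | (1R,2R,4S)-2-bromo-4-[(5R)-5-hydroxy-6-methylhepta-1,6-dien-2-yl]-1-methyl-7-oxabicyclo[2.2.1]heptane | C=C(C)[C@H](O)CCC(=C)[C@@]12CC[C@@](C)(O1)[C@H](Br)C2
A5 | alternative 3 | (1S,2S)-1-bromo-2-chloro-1-methyl-4-[(E)-6-methylhept-5-en-2-ylidene]cyclohexane | C/C(CCC=C(C)C)=C1/CC[C@](C)(Br)[C@@H](Cl)C1
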